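Abbreviations used throughout: MOM = methoxymethyl, TBS = tert-butyldimethylsilyl, TIPS = triisopropylsilyl, Ar = 4-methoxy-2-(methoxymethoxy)-3-(3-methylbut-2-en-1-yl)phenyl (ring B in protected form). Atom labels follow isoflavan numbering (O1, C2, C3, C4, C4a, C5 to C8, C8a; ring B C1' to C6').

## Structural features

The target is an isoflavan: benzene ring A is fused through C4a and C8a to the dihydropyran ring C, and aryl ring B hangs from C3 through the C3–C1' bond. C3 is the only stereocentre and is (R); it has no stereogenic neighbour and is benzylic but not next to a carbonyl group, so it should be configurationally stable once set. Ring A keeps a single hydrogen (C6): C4a carries C4, C5 an OMe, C7 a free OH, C8 a formyl group hydrogen-bonded to that OH, and C8a the ring oxygen O1. Ring B is substituted at four contiguous positions, with the 2'-OH squeezed between C1' and the 3'-prenyl group and the 4'-OMe beyond. The fragile parts are the prenyl alkene next to a phenol (acid closes it to a 2,2-dimethylchroman, and it does not survive hydrogenation or electrophilic oxidants), the salicylaldehyde unit and the two free phenols. The real difficulty is ring A: three differently substituted oxygens and two carbon substituents must be placed so that the formyl group sits at C8 and not at C6, and substitution or metalation of a phloroglucinol-type ring does not tell these positions apart reliably. The key step avoids this by building ring A from open-chain pieces: C4a, C5, C6 and C7 come from a diazo enone attached to C4, C8 and C8a from an oxygenated alkyne, and each atom brings its own substituent.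

## Logic of the disconnections

38 from 37. Only protecting-group bonds are cut: the two C–OMe bonds of the acetal on C8 and the O–CH2 bond of the acetal on the 2'-oxygen. The aldehyde and the prenyl-flanked phenol are the most delicate functions, so they stay masked until the end and all earlier steps may use bases, organometals, hydride and phosphines. The forward hydrolysis must be mild enough not to protonate the prenyl alkene next to the freed 2'-OH.

37 from 36. The O1–C2 bond is cut, which opens ring C to a chain ending in a primary alcohol. The forward step is a dehydrative six-membered etherification through the C8a phenol. The C7 phenol cannot reach C2, and the 2'-oxygen must stay blocked because it could otherwise close a five-membered ring on the same carbon. C2 is a CH2 group, so C3 is not at risk.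

36 from 35. Two O–Si bonds are cut (C8a–O–Si and C2–O–Si). Both silyl groups must fall in one fluoride operation while the two acetals survive.

35 from 25 and 31. Ring A is taken apart at C7–C8, C4a–C8a and C6–C7; the C4a–C5 bond goes back to the acyl–vinyl bond of a diazo ketone. A pentasubstituted arene is thereby reduced to a linear diazo enone and a three-carbon alkyne, and no arene substitution chemistry is needed. The forward step demands the correct orientation of ketene and alkyne and a clean 1,2-shift of the diazo ketone.

31 from 26 and 27. The bond between the acetal carbon and the new alkyne carbon and the O–Si bond are cut. A one-carbon homologation of an ester through an ynolate gives the oxygenated alkyne in one operation; the ynolate must be silylated on oxygen.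

25 from 22. The C=N2 bond at C4a is cut. 22 has a single enolisable position, so the diazo group can be introduced only where it is wanted.

22 from 19 and 20. The C7–C5 bond (acyl to vinyl carbon) is cut. The metalated form of 20 brings C5, C6 and the C5 methoxy group; the acyl partner must stop at single addition, which is why an N-methoxy-N-methylamide is used.

19 from 16 through 18 and 17. These are functional-group changes only: ester to amide, O–Si, and removal of the auxiliary by reduction of its acyl carbon to the C2 alcohol. The hydride step must distinguish the imide from the methyl ester. The methyl ester is accepted because it later exchanges to the amide under standard conditions, which a bulkier ester would not.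

16 from 13 and 14. The C3–C4 bond is cut; this is the step that creates the stereocentre. A conjugate addition of an auxiliary-bound enolate to 14 delivers C4, C4a and C7 at the correct oxidation level, and the auxiliary must control the enolate face.

13 from 10 and 11. The N–acyl bond is cut. The auxiliary has to be the (R)-enantiomer to lead to (3R).

10 from 5 and 6 through 8. The C1'–CH2 bond is cut. Ring B is metalated next to its acetal oxygen and captured by the two-carbon electrophile 6, then the alcohol is oxidised. The metalation must occur on the ring and not at the prenyl CH2.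

5 from 2 and 3, and 2 from 1. The C3'–prenyl bond and the O–CH2 bond are cut. The position between the two oxygens of 2 is the most acidic, so the prenyl group goes exactly where it is needed. The same acetal group later directs the second metalation, blocks the 2'-oxygen during ring C closure and leaves together with the C8 acetal.

## Other disconnections considered

Alternative 1: The cut is the C3–C1' bond, made after adding a temporary C4–O2' bond, so that the isoflavan is traced back to the cis-pterocarpan A3.
- Forward key step: the ring A chromene A1 and the ring B iodophenol A2 react under Pd(OAc)2, a chiral bisphosphine and Ag2CO3. Oxidative addition to zerovalent palladium, iodide abstraction by silver, syn-carbopalladation of the C3=C4 alkene (aryl to C3, divalent palladium at benzylic C4) and C–O bond formation would give A3. Reductive cleavage of the benzylic C4–O bond and unmasking follow.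
- In favour: two arene halves are joined late, C3 is set by a catalyst and not by a stoichiometric auxiliary, the 2'-oxygen is protected by the ring itself, and no diazo compound or photochemistry is needed.
- Against: A1 already contains the complete ring A pattern, so the C6/C8 problem is only moved into the synthesis of A1. Facial control has to come from a bisphosphine on a cationic, silver-treated palladium centre, a less secure element than an auxiliary. The ortho-prenyl phenol of A2 can divert the arylpalladium. The ring opening cannot use catalytic hydrogenolysis (the prenyl group would be saturated), and acid/hydride conditions pass through a C4 cation beside the freed 2'-OH and the prenyl group.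
- Comparison: on convergence and step economy this alternative is the better one. On mechanism it is the equal in bond-forming efficiency (two bonds and one ring in the key step) but weaker in stereocontrol. On structure the chosen plan is stronger, because it answers the substitution problem of ring A that this alternative leaves open.

Alternative 2: The cuts are C3–C4 and the O1–C2 bond at the acyl oxidation level.
- Forward key step: the ring A sulfone A4 releases an ortho-quinone methide under base; the arylacetic acid 10, activated with pivaloyl chloride and bound to benzotetramisole as an ammonium enolate, adds through C3 to the methylene carbon and the phenoxide then acylates, closing ring C as the dihydrocoumarin A5. Reduction of the lactone and a second ring closure as in step 15 would be needed afterwards.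
- In favour: the C3 stereocentre is made catalytically from the same acid 10 without attaching and removing an auxiliary, which saves about three steps before the key step and is a point on which this alternative is better. The conditions are mild, and ring A starts as a stable arene.
- Against: A4 again needs a pentasubstituted ring A with the CH2 group at C4a and the masked aldehyde at C8 installed by arene substitution. The unsubstituted quinone methide is prone to oligomerise and offers the catalyst little to discriminate. The C3–H of A5 is an acidic α-aryl lactone proton under the basic conditions. C2 arrives as a carbonyl, so the endgame needs a reduction and a re-closure.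
- Comparison: equal in number of rings formed in the key step and better in atom economy of the stereocontrol, but weaker in structure (ring A pattern unsolved) and not shorter overall once the redox correction is counted.

Alternative 3: The cuts are the ring B bonds C1'–C2', C2'–C3' and C4'–C5'.
- Forward key step: the chroman-3-yl diazo enone A6 undergoes photochemical Wolff rearrangement to a vinylketene, which combines with the methoxyalkyne A7 and closes ring B, giving the isoflavan A8; desilylation and formylation at C8 would follow.
- In favour: it is the same reaction class as the chosen plan, and the diazo carbon of A6 is unsubstituted, so the competing 1,2-hydrogen shift of the chosen diazo ketone cannot occur; on this mechanistic point the alternative is better. The OH/prenyl/OMe triad of ring B is delivered in one step with the 2'-OH free, so no directed metalation sequence and no final acid deprotection of ring B is needed, which is also better.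
- Against: ring A and the stereocentre must first be made as a chroman by conventional chemistry. The formyl group is missing and has to be introduced last, ortho to the 7-OH, where C6 and C8 compete; this is exactly the hardest selectivity of the target, now at the final step and in the presence of the prenyl phenol. The C3–H of A6 is γ to the enone carbonyl and may be lost through a dienolate.
- Comparison: equal in step count, better in the security of the Wolff step and in protecting-group economy on ring B, but weaker in structure, because the benzannulation is spent on the ring that is easy to make and the difficult ring is left to arene substitution.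

Key step: step 13

Remarks on the chemistry:
- C3 of the target is (R). All side-chain intermediates keep the same spatial arrangement and the same CIP ranking (oxygenated carbon > aryl > CH2 > H), so all are (R).
- The (R)-4-benzyl oxazolidinone is required for this configuration.
- Besides the three bonds made to the alkyne and in the ring closure, ring A needs a fourth new C–C bond, C4a–C5, which arises from the 1,2-vinyl shift of the Wolff rearrangement.

## Route

Step 1
Reactants: 1 3-methoxyphenol
Product: 2 1-methoxy-3-(methoxymethoxy)benzene
Conditions: MOMCl, i-Pr2NEt, CH2Cl2, 0 °C → rt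
Reagents that add atoms: chloromethyl methyl ether COCCl
Why: O-alkylation of the phenol (Williamson-type etherification) installs the acetal that later directs both metalations and masks the 2'-oxygen to the end.

Step 2
Reactants: 2 1-methoxy-3-(methoxymethoxy)benzene; 3 1-bromo-3-methylbut-2-ene
Product: 5 1-methoxy-3-(methoxymethoxy)-2-(3-methylbut-2-en-1-yl)benzene, via aryllithium 4 (not isolated)
Conditions: n-BuLi, THF, 0 °C → rt; CuI (10 mol %), 3, −78 °C → rt
Reagents that add atoms: none
Why: Directed ortho-metalation occurs at the position flanked by both oxygens, and copper-catalysed allylic substitution at the primary carbon of 3 gives the linear prenyl group.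

Step 3
Reactants: 5 1-methoxy-3-(methoxymethoxy)-2-(3-methylbut-2-en-1-yl)benzene; 6 oxirane
Product: 8 2-Ar-ethan-1-ol, via aryllithium 7 (not isolated)
Conditions: s-BuLi, TMEDA, THF, −78 °C; 6, −78 °C → rt; H2O
Reagents that add atoms: none
Why: Second directed ortho-metalation; the acetal oxygen is the stronger director, so lithiation goes ortho to it (para to OMe), kinetic conditions disfavour deprotonation of the prenyl CH2, and the aryllithium opens the epoxide.

Step 4
Reactants: 8 2-Ar-ethan-1-ol
Product: 10 Ar-acetic acid, via arylacetaldehyde 9 (not isolated)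
Conditions: TEMPO (10 mol %), PhI(OAc)2, MeCN–H2O, rt
Reagents that add atoms: water O
Why: Oxoammonium-mediated oxidation of the primary alcohol to the aldehyde and, through its hydrate, to the acid; the oxidant system leaves trisubstituted alkenes and aryl ethers alone.

Step 5
Reactants: 10 Ar-acetic acid; 11 (4R)-4-benzyl-1,3-oxazolidin-2-one
Product: 13 (4R)-4-benzyl-3-(Ar-acetyl)-1,3-oxazolidin-2-one, via mixed pivalic anhydride 12 (not isolated)
Conditions: t-BuCOCl, Et3N, THF, −20 °C; LiCl, 11, −20 °C → rt
Reagents that add atoms: none
Why: N-acylation of the auxiliary through the mixed anhydride; the hindered pivaloyl carbonyl directs attack to the arylacetyl carbonyl.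

Step 6
Reactants: 13 (4R)-4-benzyl-3-(Ar-acetyl)-1,3-oxazolidin-2-one; 14 methyl acrylate
Product: 16 methyl (4R)-4-Ar-5-[(4R)-4-benzyl-2-oxo-1,3-oxazolidin-3-yl]-5-oxopentanoate, via chlorotitanium enolate 15 (not isolated)
Conditions: TiCl3(OiPr) (from TiCl4 and Ti(OiPr)4, 3:1), i-Pr2NEt, CH2Cl2, 0 °C; 14, 0 °C; cold aqueous quench
Reagents that add atoms: none
Why: Auxiliary-controlled (Evans-type) titanium enolate Michael addition: soft enolisation gives the chelated Z-enolate, the acrylate adds to the face opposite the benzyl group, and with the (R)-auxiliary this sets C3 as (R); a cold quench guards the acidic α-aryl centre against epimerisation.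

Step 7
Reactants: 16 methyl (4R)-4-Ar-5-[(4R)-4-benzyl-2-oxo-1,3-oxazolidin-3-yl]-5-oxopentanoate
Product: 17 methyl (4R)-4-Ar-5-hydroxypentanoate
Conditions: LiBH4, H2O (1 equiv), Et2O, 0 °C
Reagents that add atoms: none
Why: Borohydride reduction of the activated imide carbonyl, which is more electrophilic than the methyl ester, releases the auxiliary; limited reagent at 0 °C and immediate use of 17 restrain ester reduction and lactonisation, and C3 is not touched.

Step 8
Reactants: 17 methyl (4R)-4-Ar-5-hydroxypentanoate
Product: 18 methyl (4R)-4-Ar-5-(TBS-oxy)pentanoate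
Conditions: TBSCl, imidazole, DMF, 0 °C → rt
Reagents that add atoms: tert-butyldimethylsilyl chloride CC(C)(C)[Si](C)(C)Cl
Why: Standard silylation of the primary alcohol; the silyl ether survives the organolithium, amide-base and photochemical steps and leaves later together with the aryl silyl ether.

Step 9
Reactants: 18 methyl (4R)-4-Ar-5-(TBS-oxy)pentanoate
Product: 19 (4R)-4-Ar-5-(TBS-oxy)-N-methoxy-N-methylpentanamide
Conditions: MeNH(OMe)·HCl, i-PrMgCl, THF, −20 → 0 °C
Reagents that add atoms: N,O-dimethylhydroxylamine hydrochloride CNOC.Cl
Why: Aminolysis of the methyl ester by the magnesium amide gives the Weinreb amide; no acidic or epimerisable centre lies next to the reacting carbonyl.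

Step 10
Reactants: 19 (4R)-4-Ar-5-(TBS-oxy)-N-methoxy-N-methylpentanamide; 20 methoxyethene
Product: 22 (6R)-6-Ar-7-(TBS-oxy)-2-methoxyhept-1-en-3-one, via 1-methoxyvinyllithium 21 (not isolated)
Conditions: 20, t-BuLi, THF, −78 → 0 °C; then 19, −78 °C; H2O
Reagents that add atoms: none
Why: α-Lithiation of the enol ether and Weinreb ketone synthesis; the chelated tetrahedral adduct prevents double addition, and the neutral aqueous quench spares the enol ether.

Step 11
Reactants: 22 (6R)-6-Ar-7-(TBS-oxy)-2-methoxyhept-1-en-3-one
Product: 25 (6R)-6-Ar-7-(TBS-oxy)-4-diazo-2-methoxyhept-1-en-3-one, via lithium enolate 23 (not isolated), via trifluoroacetyl ketone 24 (not isolated)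
Conditions: LiN(SiMe3)2, THF, −78 °C; CF3CO2CH2CF3; then MsN3, Et3N, H2O, MeCN, rt
Reagents that add atoms: methanesulfonyl azide CS(=O)(=O)N=[N+]=[N-]
Why: Detrifluoroacetylative diazo transfer: the only enolisable position is acylated, and the activated 1,3-dicarbonyl accepts the diazo group with loss of the trifluoroacetyl unit; the enone is electron-rich and a poor Michael acceptor for the amide base.

Step 12
Reactants: 26 methyl 2,2-dimethoxyacetate; 27 dibromomethane
Product: 31 3,3-dimethoxy-1-(TIPS-oxy)prop-1-yne, via dibromomethyllithium 28 (not isolated), via lithium dibromo enolate 29 (not isolated), via lithium ynolate 30 (not isolated)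
Conditions: 27, lithium 2,2,6,6-tetramethylpiperidide, THF, −78 °C; 26; LiN(SiMe3)2; n-BuLi, −78 °C → rt; i-Pr3SiCl, 0 °C
Reagents that add atoms: chlorotri(propan-2-yl)silane CC(C)[Si](Cl)(C(C)C)C(C)C
Why: Kowalski ester homologation: bromine–lithium exchange on the dibromo enolate triggers a 1,2-shift to the ynolate, and the bulky silyl chloride traps it on oxygen to give the siloxyalkyne.

Step 13
Reactants: 25 (6R)-6-Ar-7-(TBS-oxy)-4-diazo-2-methoxyhept-1-en-3-one; 31 3,3-dimethoxy-1-(TIPS-oxy)prop-1-yne
Product: 35 4-[(2R)-2-Ar-3-(TBS-oxy)propyl]-2-(dimethoxymethyl)-5-methoxy-3-(TIPS-oxy)phenol, via vinylketene 32 (not isolated), via vinylcyclobutenone 33 (not isolated), via dienylketene 34 (not isolated)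
Conditions: 31 (1.5–2 equiv), hν (450 W medium-pressure Hg lamp, Pyrex filter), degassed ClCH2CH2Cl, rt; then 80 °C
Reagents that add atoms: none
Why: Irradiation of 25 causes a photochemical Wolff rearrangement, in which loss of N2 and a 1,2-shift of the 1-methoxyvinyl group from the carbonyl carbon to the diazo carbon (forming C4a–C5) give vinylketene 32. The electron-rich alkyne 31 adds to the ketene C=C in a polar [2+2] cycloaddition, its nucleophilic carbon (the one bearing the acetal) bonding to the ketene carbonyl carbon (C7–C8) and its oxygenated carbon to the ketene α-carbon (C4a–C8a), which gives cyclobutenone 33. On warming, 33 opens by a 4π electrocyclic reaction (cleaving C4a–C7) to dienylketene 34, and ring A then closes by a thermal disrotatory 6π electrocyclisation (C6–C7) followed by tautomerisation of the cyclohexadienone, so that the former ketene oxygen becomes the free C7 phenol. The closest known reaction type is the Danheiser benzannulation in its diazo ketone variant with siloxyalkynes, which gives resorcinol monosilyl ethers. No stereocentre is created, since the quaternary carbon of 33 is erased on ring opening, and C3 lies outside the reacting chain. The step needs the regiochemistry of the ketene–alkyne union, which the polarisation of 31 by its silyloxy group secures, and it needs vinyl migration to outrun a carbene-type 1,2-hydrogen shift from C4, which the s-Z conformer of the diazo ketone and the good migrating ability of the sp2 group favour. The prenyl alkene is far less reactive toward the ketene than 31, and the acetal and silyl ethers are inert, so OMe, OH, acetal carbon, silyl ether and the C4 chain each arrive on their own ring atom.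

Step 14
Reactants: 35 4-[(2R)-2-Ar-3-(TBS-oxy)propyl]-2-(dimethoxymethyl)-5-methoxy-3-(TIPS-oxy)phenol
Product: 36 4-[(2R)-2-Ar-3-hydroxypropyl]-2-(dimethoxymethyl)-5-methoxybenzene-1,3-diol
Conditions: Bu4NF, THF, 0 °C → rt; H2O; crude product carried on
Reagents that add atoms: none
Why: Fluoride cleaves the aryl silyl ether and the primary alkyl silyl ether in one operation; both acetals are stable to the basic medium, and the acid-labile ortho-hydroxy acetal is not exposed to silica.

Step 15
Reactants: 36 4-[(2R)-2-Ar-3-hydroxypropyl]-2-(dimethoxymethyl)-5-methoxybenzene-1,3-diol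
Product: 37 (3R)-3-Ar-8-(dimethoxymethyl)-5-methoxy-3,4-dihydro-2H-chromen-7-ol
Conditions: PPh3, DIAD, THF (0.01 M), 0 °C → rt
Reagents that add atoms: none
Why: Intramolecular Mitsunobu etherification: the activated primary alcohol is displaced by the C8a phenol in a six-membered closure; the C7 phenol cannot reach C2, the 2'-oxygen is blocked so no five-membered ring can form, and the reacting carbon is a CH2 so C3 keeps its configuration.

Step 16
Reactants: 37 (3R)-3-Ar-8-(dimethoxymethyl)-5-methoxy-3,4-dihydro-2H-chromen-7-ol
Product: 38 (3R)-7-hydroxy-3-[2-hydroxy-4-methoxy-3-(3-methylbut-2-en-1-yl)phenyl]-5-methoxy-3,4-dihydro-2H-chromene-8-carbaldehyde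
Conditions: 3 M aq. HCl, MeOH–THF, 40 °C
Reagents that add atoms: water O
Why: Acid-catalysed hydrolysis of the dimethyl acetal (assisted by the flanking phenols) and of the aryl MOM ether; methanol traps the released one-carbon unit as dimethoxymethane, and dilute acid at this temperature should not protonate the trisubstituted alkene.

## Compound list

1 | 3-methoxyphenol | COc1cccc(O)c1 | starting material
2 | 1-methoxy-3-(methoxymethoxy)benzene | COCOc1cccc(OC)c1 | intermediate
3 | 1-bromo-3-methylbut-2-ene (prenyl bromide) | CC(C)=CCBr | starting material
4 | [2-methoxy-6-(methoxymethoxy)phenyl]lithium (not isolated) | [Li]c1c(OC)cccc1OCOC | intermediate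
5 | 1-methoxy-3-(methoxymethoxy)-2-(3-methylbut-2-en-1-yl)benzene | COCOc1cccc(OC)c1CC=C(C)C | intermediate
6 | oxirane | C1CO1 | starting material
7 | [4-methoxy-2-(methoxymethoxy)-3-(3-methylbut-2-en-1-yl)phenyl]lithium (not isolated) | [Li]c1ccc(OC)c(CC=C(C)C)c1OCOC | intermediate
8 | 2-[4-methoxy-2-(methoxymethoxy)-3-(3-methylbut-2-en-1-yl)phenyl]ethan-1-ol | COc1ccc(CCO)c(OCOC)c1CC=C(C)C | intermediate
9 | [4-methoxy-2-(methoxymethoxy)-3-(3-methylbut-2-en-1-yl)phenyl]acetaldehyde (not isolated) | COc1ccc(CC=O)c(OCOC)c1CC=C(C)C | intermediate
10 | [4-methoxy-2-(methoxymethoxy)-3-(3-methylbut-2-en-1-yl)phenyl]acetic acid | COc1ccc(CC(=O)O)c(OCOC)c1CC=C(C)C | intermediate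
11 | (4R)-4-benzyl-1,3-oxazolidin-2-one | O=C1N[C@H](Cc2ccccc2)CO1 | starting material
12 | Ar-acetic pivalic anhydride (not isolated) | COc1ccc(CC(=O)OC(=O)C(C)(C)C)c(OCOC)c1CC=C(C)C | intermediate
13 | (4R)-4-benzyl-3-(Ar-acetyl)-1,3-oxazolidin-2-one | COc1ccc(CC(=O)N2[C@H](Cc3ccccc3)COC2=O)c(OCOC)c1CC=C(C)C | intermediate
14 | methyl acrylate | C=CC(=O)OC | starting material
15 | dichloro(isopropoxy)titanium Z-enolate of 13 (not isolated) | COc1ccc(/C=C(\O[Ti](Cl)(Cl)OC(C)C)N2[C@H](Cc3ccccc3)COC2=O)c(OCOC)c1CC=C(C)C | intermediate
16 | methyl (4R)-4-Ar-5-[(4R)-4-benzyl-2-oxo-1,3-oxazolidin-3-yl]-5-oxopentanoate | COc1ccc([C@@H](CCC(=O)OC)C(=O)N2[C@H](Cc3ccccc3)COC2=O)c(OCOC)c1CC=C(C)C | intermediate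
17 | methyl (4R)-4-Ar-5-hydroxypentanoate | COc1ccc([C@@H](CCC(=O)OC)CO)c(OCOC)c1CC=C(C)C | intermediate
18 | methyl (4R)-4-Ar-5-[(tert-butyldimethylsilyl)oxy]pentanoate | COc1ccc([C@@H](CCC(=O)OC)CO[Si](C)(C)C(C)(C)C)c(OCOC)c1CC=C(C)C | intermediate
19 | (4R)-4-Ar-5-[(tert-butyldimethylsilyl)oxy]-N-methoxy-N-methylpentanamide | COc1ccc([C@@H](CCC(=O)N(C)OC)CO[Si](C)(C)C(C)(C)C)c(OCOC)c1CC=C(C)C | intermediate
20 | methoxyethene (methyl vinyl ether) | COC=C | starting material
21 | (1-methoxyethenyl)lithium (not isolated) | [Li]C(=C)OC | intermediate
22 | (6R)-6-Ar-7-[(tert-butyldimethylsilyl)oxy]-2-methoxyhept-1-en-3-one | COc1ccc([C@@H](CCC(=O)C(=C)OC)CO[Si](C)(C)C(C)(C)C)c(OCOC)c1CC=C(C)C | intermediate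
23 | lithium enolate of 22 at C4 (not isolated) | COc1ccc([C@@H](CC=C(O[Li])C(=C)OC)CO[Si](C)(C)C(C)(C)C)c(OCOC)c1CC=C(C)C | intermediate
24 | (6R)-6-Ar-7-[(tert-butyldimethylsilyl)oxy]-2-methoxy-4-(trifluoroacetyl)hept-1-en-3-one (not isolated) | COc1ccc([C@@H](CC(C(=O)C(F)(F)F)C(=O)C(=C)OC)CO[Si](C)(C)C(C)(C)C)c(OCOC)c1CC=C(C)C | intermediate
25 | (6R)-6-Ar-7-[(tert-butyldimethylsilyl)oxy]-4-diazo-2-methoxyhept-1-en-3-one | COc1ccc([C@@H](CC(=[N+]=[N-])C(=O)C(=C)OC)CO[Si](C)(C)C(C)(C)C)c(OCOC)c1CC=C(C)C | intermediate
26 | methyl 2,2-dimethoxyacetate | COC(OC)C(=O)OC | starting material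
27 | dibromomethane | BrCBr | starting material
28 | (dibromomethyl)lithium (not isolated) | [Li]C(Br)Br | intermediate
29 | lithium 2,2-dibromo-1-(dimethoxymethyl)ethen-1-olate (not isolated) | [Li]OC(=C(Br)Br)C(OC)OC | intermediate
30 | lithium 3,3-dimethoxyprop-1-yn-1-olate (not isolated) | [Li]OC#CC(OC)OC | intermediate
31 | 3,3-dimethoxy-1-[(triisopropylsilyl)oxy]prop-1-yne | COC(OC)C#CO[Si](C(C)C)(C(C)C)C(C)C | intermediate
32 | 2-[(2R)-2-Ar-3-[(tert-butyldimethylsilyl)oxy]propyl]-3-methoxybuta-1,3-dien-1-one (not isolated) | COc1ccc([C@@H](CC(=C=O)C(=C)OC)CO[Si](C)(C)C(C)(C)C)c(OCOC)c1CC=C(C)C | intermediate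
33 | 4-[(2R)-2-Ar-3-[(tert-butyldimethylsilyl)oxy]propyl]-2-(dimethoxymethyl)-4-(1-methoxyethenyl)-3-[(triisopropylsilyl)oxy]cyclobut-2-en-1-one, both epimers at the ring carbon (not isolated) | COc1ccc([C@@H](CC2(C(=C)OC)C(=O)C(C(OC)OC)=C2O[Si](C(C)C)(C(C)C)C(C)C)CO[Si](C)(C)C(C)(C)C)c(OCOC)c1CC=C(C)C | intermediate
34 | (3E)-4-[(2R)-2-Ar-3-[(tert-butyldimethylsilyl)oxy]propyl]-2-(dimethoxymethyl)-5-methoxy-3-[(triisopropylsilyl)oxy]hexa-1,3,5-trien-1-one (not isolated) | COc1ccc([C@@H](C/C(C(=C)OC)=C(\O[Si](C(C)C)(C(C)C)C(C)C)C(=C=O)C(OC)OC)CO[Si](C)(C)C(C)(C)C)c(OCOC)c1CC=C(C)C | intermediate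
35 | 4-[(2R)-2-Ar-3-[(tert-butyldimethylsilyl)oxy]propyl]-2-(dimethoxymethyl)-5-methoxy-3-[(triisopropylsilyl)oxy]phenol | COc1ccc([C@@H](Cc2c(OC)cc(O)c(C(OC)OC)c2O[Si](C(C)C)(C(C)C)C(C)C)CO[Si](C)(C)C(C)(C)C)c(OCOC)c1CC=C(C)C | intermediate
36 | 4-[(2R)-2-Ar-3-hydroxypropyl]-2-(dimethoxymethyl)-5-methoxybenzene-1,3-diol | COc1ccc([C@@H](Cc2c(OC)cc(O)c(C(OC)OC)c2O)CO)c(OCOC)c1CC=C(C)C | intermediate
37 | (3R)-3-Ar-8-(dimethoxymethyl)-5-methoxy-3,4-dihydro-2H-chromen-7-ol | COc1ccc([C@@H]2COc3c(C(OC)OC)c(O)cc(OC)c3C2)c(OCOC)c1CC=C(C)C | intermediate
38 | (3R)-7-hydroxy-3-[2-hydroxy-4-methoxy-3-(3-methylbut-2-en-1-yl)phenyl]-5-methoxy-3,4-dihydro-2H-chromene-8-carbaldehyde | COc1ccc([C@@H]2COc3c(C=O)c(O)cc(OC)c3C2)c(O)c1CC=C(C)C | target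

## Step count and least certain steps

Total: 16 steps. Longest linear sequence: 15 steps (steps 1 to 11, then 13 to 16); step 12 is a one-step branch.

Step 13 (key step). The most likely failure is loss of nitrogen from the conformer that cannot rearrange in concert, giving a free acyl carbene that undergoes a 1,2-hydrogen shift from C4 to a dienone instead of vinyl migration. Slow capture of the ketene by the inductively deactivated alkyne, with ketene dimerisation, is the second concern.
Fallback, setting out from 18 and returning at 35: the same vinylketene is generated thermally from a cyclobutenone, so no carbene is involved. Deprotonation of 18 with LiN(i-Pr)2 and O-phosphorylation with diethyl chlorophosphate should give the ketene acetal phosphate F1. Elimination with t-BuLi at −78 °C would give the 1-methoxyalkyne F2. Cycloaddition of F2 with ketene made in the flask from acetyl chloride and Et3N would give the 2-alkyl-3-methoxycyclobutenone F3. Heating F3 with 31 in toluene at 80–110 °C opens the four-membered ring to 32, and the cascade continues to 35.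

Step 3. Deprotonation may occur at the prenyl CH2, which is both benzylic and allylic, or ortho to the OMe group, because the alkyllithium base is not fully guided by the acetal oxygen; the result would be loss of regiocontrol.
Fallback, setting out from 1 and returning at 8: the side chain is installed first and the prenyl group last, at the only position lying between two oxygens. Magnesium-mediated ortho-formylation of 1 (MgCl2, Et3N, paraformaldehyde) should give 2-hydroxy-4-methoxybenzaldehyde F4. Protection with MOMCl gives 4-methoxy-2-(methoxymethoxy)benzaldehyde F5. Wittig methylenation gives the styrene F6. Hydroboration–oxidation (9-BBN, then H2O2, NaOH) gives 2-[4-methoxy-2-(methoxymethoxy)phenyl]ethan-1-ol F7. Double deprotonation of F7 with n-BuLi and CuI-catalysed reaction with 3 then give 8.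

Step 6. The Lewis-acidic titanium may strip the MOM group or initiate acrylate polymerisation, the aryl-stabilised enolate may add sluggishly, and the acidic α-aryl centre may epimerise before the quench.
Fallback, setting out from 13 and returning at 19: a sodium enolate alkylation replaces the Michael addition. NaN(SiMe3)2 and allyl iodide at −78 °C should give the allylated imide F8 with the same facial sense. LiBH4 gives the alcohol F9, and TBSCl gives the silyl ether F10. 9-BBN, which prefers the terminal alkene over the trisubstituted prenyl alkene, followed by H2O2 and NaOH gives the primary alcohol F11. Oxidation as in step 4 gives the acid F12, and carbodiimide coupling with N,O-dimethylhydroxylamine gives 19.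

Step 7. Over-reduction of the methyl ester, or lactonisation of the δ-hydroxy ester during isolation, would lower the amount of 17 reaching step 8.
Fallback, setting out from 16 and returning at 19: the lactone is made on purpose. NaBH4 in THF–H2O reduces only the imide to 17, which is closed with catalytic pyridinium tosylate in warm toluene to the δ-lactone F13. Opening with MeNH(OMe)·HCl and i-PrMgCl gives the hydroxy amide F14, and silylation as in step 8 gives 19.

Step 12. The 1,2-shift of the carbenoid may fail because the migrating dimethoxymethyl group is electron-poor, or a lithiated intermediate may expel methoxide.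
Fallback, setting out from 26 and returning at 30 (and so at 31): the ynolate is made by oxidation instead of rearrangement. Reduction of 26 with i-Bu2AlH at −78 °C gives dimethoxyacetaldehyde F15. Ohira–Bestmann homologation (dimethyl 1-diazo-2-oxopropylphosphonate, K2CO3, MeOH) gives 3,3-dimethoxyprop-1-yne F16. Lithiation with n-BuLi and oxidation of the acetylide with lithium tert-butyl peroxide give 30, which is silylated as in step 12.

Step 16. Once the 2'-OH is free, protonation of the prenyl alkene and ring closure to a dimethylchroman may set in before the MOM cleavage is complete.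
Fallback, setting out from 37 and returning at 38: the two acetals are removed separately and the MOM group without protic acid. Pyridinium tosylate in wet acetone at rt should hydrolyse only the dimethyl acetal to the MOM-protected aldehyde F17. Trimethylsilyl triflate with 2,2'-bipyridyl in CH2Cl2 at 0 °C, followed by water, then converts the aryl MOM ether through the silyl ether into the phenol 38.

## Further compounds

F1 | step 13 | diethyl (4R)-4-Ar-5-[(tert-butyldimethylsilyl)oxy]-1-methoxypent-1-en-1-yl phosphate (E/Z mixture) | COc1ccc([C@@H](CC=C(OC)OP(=O)(OCC)OCC)CO[Si](C)(C)C(C)(C)C)c(OCOC)c1CC=C(C)C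
F2 | step 13 | tert-butyl{[(2R)-2-Ar-5-methoxypent-4-yn-1-yl]oxy}dimethylsilane | COc1ccc([C@@H](CC#COC)CO[Si](C)(C)C(C)(C)C)c(OCOC)c1CC=C(C)C
F3 | step 13 | 2-[(2R)-2-Ar-3-[(tert-butyldimethylsilyl)oxy]propyl]-3-methoxycyclobut-2-en-1-one | COc1ccc([C@@H](CC2=C(OC)CC2=O)CO[Si](C)(C)C(C)(C)C)c(OCOC)c1CC=C(C)C
F4 | step 3 | 2-hydroxy-4-methoxybenzaldehyde | COc1ccc(C=O)c(O)c1
F5 | step 3 | 4-methoxy-2-(methoxymethoxy)benzaldehyde | COCOc1cc(OC)ccc1C=O
F6 | step 3 | 1-ethenyl-4-methoxy-2-(methoxymethoxy)benzene | COCOc1cc(OC)ccc1C=C
F7 | step 3 | 2-[4-methoxy-2-(methoxymethoxy)phenyl]ethan-1-ol | COCOc1cc(OC)ccc1CCO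
F8 | step 6 | (4R)-4-benzyl-3-[(2R)-2-Ar-pent-4-enoyl]-1,3-oxazolidin-2-one | COc1ccc([C@@H](CC=C)C(=O)N2[C@H](Cc3ccccc3)COC2=O)c(OCOC)c1CC=C(C)C
F9 | step 6 | (2R)-2-Ar-pent-4-en-1-ol | COc1ccc([C@@H](CC=C)CO)c(OCOC)c1CC=C(C)C
F10 | step 6 | tert-butyl{[(2R)-2-Ar-pent-4-en-1-yl]oxy}dimethylsilane | COc1ccc([C@@H](CC=C)CO[Si](C)(C)C(C)(C)C)c(OCOC)c1CC=C(C)C
F11 | step 6 | (4R)-4-Ar-5-[(tert-butyldimethylsilyl)oxy]pentan-1-ol | COc1ccc([C@@H](CCCO)CO[Si](C)(C)C(C)(C)C)c(OCOC)c1CC=C(C)C
F12 | step 6 | (4R)-4-Ar-5-[(tert-butyldimethylsilyl)oxy]pentanoic acid | COc1ccc([C@@H](CCC(=O)O)CO[Si](C)(C)C(C)(C)C)c(OCOC)c1CC=C(C)C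
F13 | step 7 | (5R)-5-Ar-oxan-2-one | COc1ccc([C@@H]2COC(=O)CC2)c(OCOC)c1CC=C(C)C
F14 | step 7 | (4R)-4-Ar-5-hydroxy-N-methoxy-N-methylpentanamide | COc1ccc([C@@H](CCC(=O)N(C)OC)CO)c(OCOC)c1CC=C(C)C
F15 | step 12 | 2,2-dimethoxyacetaldehyde | COC(OC)C=O
F16 | step 12 | 3,3-dimethoxyprop-1-yne | COC(OC)C#C
F17 | step 16 | (3R)-3-Ar-7-hydroxy-5-methoxy-3,4-dihydro-2H-chromene-8-carbaldehyde | COc1ccc([C@@H]2COc3c(C=O)c(O)cc(OC)c3C2)c(OCOC)c1CC=C(C)C
A1 | alternative 1 | 8-(1,3-dioxolan-2-yl)-5-methoxy-7-(methoxymethoxy)-2H-chromene | COc1cc(OCOC)c(C3OCCO3)c2OCC=Cc12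
A2 | alternative 1 | 6-iodo-3-methoxy-2-(3-methylbut-2-en-1-yl)phenol | COc1ccc(I)c(O)c1CC=C(C)C
A3 | alternative 1 | (6aR,11aR)-4-(1,3-dioxolan-2-yl)-1,9-dimethoxy-3-(methoxymethoxy)-10-(3-methylbut-2-en-1-yl)pterocarpan (cis ring fusion) | COc1ccc2c(c1CC=C(C)C)O[C@H]1c3c(OC)cc(OCOC)c(C4OCCO4)c3OC[C@@H]21
A4 | alternative 2 | 2-(1,3-dioxolan-2-yl)-5-methoxy-3-(methoxymethoxy)-6-[(4-methylbenzenesulfonyl)methyl]phenol | COc1cc(OCOC)c(C2OCCO2)c(O)c1CS(=O)(=O)c1ccc(C)cc1
A5 | alternative 2 | (3R)-3-Ar-8-(1,3-dioxolan-2-yl)-5-methoxy-7-(methoxymethoxy)-3,4-dihydro-2H-chromen-2-one | COc1ccc([C@@H]2C(=O)Oc3c(C4OCCO4)c(OCOC)cc(OC)c3C2)c(OCOC)c1CC=C(C)C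
A6 | alternative 3 | (3E)-1-diazo-4-[(3R)-5-methoxy-7-[(triisopropylsilyl)oxy]-3,4-dihydro-2H-chromen-3-yl]but-3-en-2-one | [N-]=[N+]=CC(=O)/C=C/[C@@H]1COc2cc(O[Si](C(C)C)(C(C)C)C(C)C)cc(OC)c2C1
A7 | alternative 3 | 1-methoxy-5-methylhex-4-en-1-yne | COC#CCC=C(C)C
A8 | alternative 3 | 3-methoxy-6-[(3R)-5-methoxy-7-[(triisopropylsilyl)oxy]-3,4-dihydro-2H-chromen-3-yl]-2-(3-methylbut-2-en-1-yl)phenol | COc1ccc([C@@H]2COc3cc(O[Si](C(C)C)(C(C)C)C(C)C)cc(OC)c3C2)c(O)c1CC=C(C)C
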